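At early times the starting complex leaves along two paths, and the cedar run separates them at 20.0 min: 17.3% of it is quenched substrate, while another 17.4% has gone the other way, with 14.3% standing as complex with one exchanged.

- cedar: starting complex 0.40 M; incoming ligand 0.60 equiv; protic impurity 0.80 M; run made earlier
- flask: starting complex 0.80 M; incoming ligand 0.600 equiv; protic impurity 0.800 M; time 5.0 h

- cedar (time / min: complex with one exchanged / %, quenched substrate / %, starting complex / %): 20.0: 14.3, 17.3, 65.3; 40.0: 21.6, 26.4, 47.0; 50.0: 20.8, 27.5, 41.8; 80.0: 20.5, 36.5, 29.8; 90.0: 19.3, 40.1, 24.2

(standard deviation of a reading: 1 percentage point)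

- no earlier run changes the charge of incoming ligand; that part of a forecast is a guess

1. complex with one exchanged present at 5.0 h, in percent of the starting complex charged
2. quenched substrate present at 5.0 h, in percent of the starting complex charged
3. starting complex present at 5.0 h, in percent of the starting complex charged
4. concentration of incoming ligand at 5.0 h, in M

Taking mean levels over that interval, and one incoming ligand per exchange, so that c(incoming ligand) averages 0.205 M, my reading gives a quench constant of 0.0131 M⁻¹ min⁻¹ and an exchange constant of 0.0513 M⁻¹ min⁻¹.

The asked flask is charged with c(incoming ligand) of 0.480 M. Its starting complex therefore has two pseudo-first-order lifetimes at the charge: a quench time of 95.5 min and a shorter exchange time of 40.6 min. Their ratio, exchange time over quench time, is the split, the quench rate over the exchange rate: 0.425. The cedar run, with less ligand, starts at 0.850. The split climbs as exchange uses incoming ligand, so c(incoming ligand) is the level to watch.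

The forecast gives 16% complex with one exchanged, 48% quenched substrate, 6% starting complex and 0.02 M incoming ligand, holding that, once ligand has fallen, “After that, quenching dominates”.

The flask gives 22.9% complex with one exchanged, 51.2% quenched substrate, 9.32% starting complex and 0.0314 M incoming ligand.

    starting complex + incoming ligand ⇌ leaving ligand + complex with one exchanged (K = 23.0, k = 0.0630 M⁻¹ min⁻¹)
    complex with one exchanged + incoming ligand ⇌ leaving ligand + complex with two exchanged (K = 11.0, k = 0.120 M⁻¹ min⁻¹)
    protic impurity + starting complex → quenched substrate (k = 0.0120 M⁻¹ min⁻¹)

In this flask, c(incoming ligand) stood at 0.0268 M after 2.50 h and was higher at 5.0 h. With 0.0314 M of incoming ligand and 49% of the protic impurity left at 5.0 h, the split scaled from the constants read off the cedar run comes to 3.18, while the constants of the scheme, forward rates taken, give 2.37. In the same flask with 1.00 equiv of incoming ligand, the split starts at 0.255, and quenched substrate reaches 38.1%.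

(All runs stem from a simulated flask for substances that don't exist; noise was put on by code.)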